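## Structural features

The target (CNP0264497.0) is a flavone: a benzene ring A fused through the C4a–C8a bond to a 4-pyranone ring C (O1, C2, C3, C4=O), which carries a second benzene, ring B, on C2 through the C2–C1' bond. It has no stereocentre, so the whole problem is regiochemistry on two heavily oxygenated arenes. Ring A is pentasubstituted: hydrogen on C5, methyl ethers on C6 and C7, a free phenol on C8 and the ring oxygen O1 on C8a, so four oxygens stand in a row and only the one on C8 is unmethylated. Ring B repeats the theme with a free 3'-OH next to 4'-OMe and 5'-OMe. The fragile parts are the two electron-rich phenols (acidic, easily oxidised), the pyranone (opened at C2 by hydroxide or alkoxide, and reducible at C2=C3) and the four methyl ethers, which must survive whatever unmasks the phenols. The real difficulty is placing the single free hydroxyl of ring A on C8 between OMe and O1; selective demethylation of a 6,7,8-trimethoxy ring or substitution of a simpler arene does not distinguish these positions reliably. The key step exploits the fact that C5(H)–C6(OMe)–C7(OMe)–C8(OH) corresponds atom for atom to the four carbons of a 3,4-dimethoxyfuran whose own oxygen stays on C8. C4a and C8a are then the two carbons of an alkyne that brings C4 as an ester carbon and a bromine on C8a as the place-holder for O1.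

## Logic of the disconnections

18 ⇒ 17. The hydroxyls on C8 and C3' each receive a benzyl group, so the two O–CH2Ph bonds are the last ones broken in the forward direction. They are the only free phenols, and one common mask that is orthogonal to the four methyl ethers lets a single final operation release both. The gain is that 17 carries no acidic or oxidisable OH through the base- and copper-mediated steps. The demand is a debenzylation that leaves O–methyl bonds and the C2=C3 bond of ring C alone.

17 ⇒ 16. The O1–C8a bond is cut. O1 becomes the enol oxygen of a 1,3-diketone and C8a carries bromine, which is what the ring A construction delivers. Ring C disappears and an open C2–C3–C4 chain remains. The forward step must make an aryl–oxygen bond at a bromide with substituents on both ortho carbons of an electron-rich ring, which calls for copper catalysis and not plain nucleophilic aromatic substitution.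

16 ⇒ 11 + 15. The C3–C4 bond is cut. This is the convergent cut: it divides the molecule into an aryl ester (C4 with ring A) and an aryl methyl ketone (C3 and C2 with ring B) of similar size. The forward Claisen condensation requires the enolate of 15 to acylate on a hindered ortho-bromo ester without self-condensation, so an excess of a non-nucleophilic amide base is needed.

11 ⇒ 10. The O–benzyl bond on the C8 oxygen is cut, because the key step delivers this oxygen as a free phenol. The forward alkylation is simple, although the hydroxyl sits between bromine and a methoxy group.

10 ⇒ 6 + 8 (through 9). The oxygen on C8 is first reconnected to C5 as a bridge, then C4a–C5 and C8–C8a are cut. Ring A is removed altogether and its whole substitution pattern is encoded in two small pieces: 6 supplies C5 to C8 with both methyl ethers and the future phenol oxygen, and 8 supplies C4a, C8a, the ester carbon C4 and the bromine. Since 6 is symmetrical, orientation in the bond-forming event is no issue. The demand falls on the second half of the forward step: the oxygen bridge of 9 must open at C5–O and not at C8–O.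

8 ⇒ 7. The C–Br bond at the alkyne terminus is cut; the forward step is electrophilic bromination of a terminal alkyne, which costs one operation and avoids storing the lachrymatory 8.

6 ⇒ 5 ⇒ 4 ⇒ 3. A carboxyl group is put back on each α-carbon (two C–CO2H bonds broken forward), the acids go back to methyl esters and the two O–CH3 bonds are cut. The esters are what make the ring accessible by condensation, and they keep the electron-rich ring stable until just before use. The forward demand is a double decarboxylation that does not destroy the acid- and air-sensitive 6.

3 ⇒ 1 + 2. The two ring C–C bonds between each α-carbon and its neighbouring β-carbon are cut. 1 supplies the ring oxygen with both α-carbons and their esters, 2 supplies both oxygenated β-carbons. The forward step is a double Claisen condensation with the alkoxide that matches the ester groups.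

15 ⇒ 14 ⇒ 13 ⇒ 12. The ketone is taken back to the secondary alcohol, the C–CH3 bond is cut to reveal an aldehyde, and the O–benzyl bond is cut. 12 is purchasable with the ring B oxygen pattern already differentiated, so no selective demethylation is needed there. The phenol must be benzylated before the organometallic addition.

## Other disconnections considered

Alternative 1: The cut is C3–C4 inside ring C with O1–C2 already in place. The precursor is 3-(benzyloxy)-2-({1-[3-(benzyloxy)-4,5-dimethoxyphenyl]ethenyl}oxy)-4,5-dimethoxybenzoic acid A1. In the forward direction the acid is converted into its chloride, the terminal CH2 of the enol ether attacks the acyl carbon to close the six-membered ring, and the oxocarbenium ion at C2 (stabilised by O1 and ring B) loses the C3 proton. The product is 8-(benzyloxy)-2-[3-(benzyloxy)-4,5-dimethoxyphenyl]-6,7-dimethoxy-4H-chromen-4-one A2, the same compound as 17.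
- In its favour: the closure is electronically well matched, and it needs no transition metal and no coupling at a hindered aryl bromide. On that point it is better than the chosen plan.
- In its favour: A2 is one deprotection from the target, whereas the chosen key step leaves five operations to go. On post-key-step economy it is better.
- Against it here: A1 requires a 1-arylvinyl group on a phenol oxygen wedged between a carboxyl and a benzyloxy group. Such enol ethers hydrolyse readily, and acid chloride formation liberates HCl.
- Against it here: it presupposes a ring A with four adjacent oxygens in three different states next to a carboxyl, which is the actual problem of the target.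
- Comparison: on structure, the chosen plan creates ring A and its differentiated oxygens in one step from 6 and 8, while this alternative only addresses ring C. On mechanism, both closures are substituent-controlled cationic events, but here the competing process is protonation of the nucleophile itself. Over the whole route the step count should be equal at best and probably higher.

Alternative 2: The cut removes C3 by breaking C2–C3 and C3–C4, which contracts ring C to the furan ring of {7-(benzyloxy)-2-[3-(benzyloxy)-4,5-dimethoxyphenyl]-5,6-dimethoxy-1-benzofuran-3-yl}oxy(tert-butyl)dimethylsilane A3. In the forward direction dichlorocarbene adds to the silyloxy-substituted C2=C3 bond of A3, the dichlorocyclopropane opens as chloride leaves, and loss of the silyl group gives the pyranone. This is a ring expansion of the Ciamician–Dennstedt type. The product is 8-(benzyloxy)-2-[3-(benzyloxy)-4,5-dimethoxyphenyl]-3-chloro-6,7-dimethoxy-4H-chromen-4-one A4.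
- In its favour: two skeletal bonds form in one metal-free operation from a cheap one-carbon source, which equals the chosen key step in bonds formed.
- In its favour: a chlorine at C3 would be a useful handle for analogues.
- Against it here: that chlorine is superfluous for this target and has to be removed reductively. Doing this together with the debenzylation raises the risk of reducing C2=C3.
- Against it here: the carbene must attack a tetrasubstituted double bond that belongs to an aromatic furan and is flanked by an aryl group, and the strong base that generates the carbene threatens the silyl enol ether.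
- Against it here: A3 needs the same pentasubstituted ring A, which is left unsolved.
- Comparison: on structure the chosen plan is stronger because it builds ring A. On mechanism both are two-bond events followed by a strain-releasing ionisation, but this one adds an atom that must be taken out again. On step economy the alternative is better after its key step (two operations against five) but not over the whole route.

Alternative 3: The cut is C8–C8a, with C4a–C5 assumed to be made earlier, so ring A unravels to a four-membered ring on a pyranone. The precursor is racemic 2-[3-(benzyloxy)-4,5-dimethoxyphenyl]-5-(2,3-dimethoxy-4-oxocyclobut-2-en-1-yl)-4H-pyran-4-one A5. In the forward direction heating opens the cyclobutenone by a four-electron electrocyclic reaction to a vinylketene. Its ketene carbon bonds to the pyranone CH next to O1 in a six-electron electrocyclisation, and tautomerisation gives 2-[3-(benzyloxy)-4,5-dimethoxyphenyl]-8-hydroxy-6,7-dimethoxy-4H-chromen-4-one A6.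
- In its favour: it follows the same strategic idea as the chosen plan. Ring A is made de novo, the C8 phenol emerges free, and C6 and C7 arrive as methyl ethers.
- In its favour: there is no ambiguity about which oxygen ends up free, because the ketene carbon can only become C8. On regiochemical certainty it is better than the chosen bridge opening.
- In its favour: rings B and C are already present, so a single debenzylation reaches the target. On convergence and post-key-step economy it is clearly better.
- Against it here: A5 requires a bond between a pyranone carbon and the sp3 carbon of a cyclobutenone that must carry hydrogen and not hydroxyl, otherwise C5 ends up oxygenated. That means a metallated or halogenated pyranone and a cross-coupling or an addition–deoxygenation sequence on sensitive four-membered rings.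
- Against it here: the pyranone carrying ring B must itself be made and functionalised selectively, and cyclisation onto a vinylogous-ester double bond may be slow enough for the ketene to be lost in other ways.
- Comparison: both key steps are pericyclic at the core and need no metal, so they are equal on mechanism. Both solve ring A, so they are equal on structure. This alternative is shorter after its key step but longer and less secure before it, whereas the chosen plan starts from two small precursors made in five simple operations.

Key step: step 6

Assumption: 6 is prepared and not bought because it is costly and keeps poorly; 9 and 14 are formed as racemates, which is immaterial because neither stereocentre survives.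

## Route

Step 1
Reactants: 1 dimethyl diglycolate (dimethyl 2,2'-oxydiacetate); 2 dimethyl oxalate
Product: 3 dimethyl 3,4-dihydroxyfuran-2,5-dicarboxylate
Conditions: NaOMe (2.2 equiv), MeOH, reflux; then aq. HCl, 0 °C
Reagents that add atoms: none
Why: Double Claisen condensation (Hinsberg-type furan synthesis): each α-carbon of 1 acylates on one carbonyl of 2, and the diketone enolises fully to the aromatic dihydroxyfuran, whose disodium salt should precipitate and pull the equilibrium over.

Step 2
Reactants: 3 dimethyl 3,4-dihydroxyfuran-2,5-dicarboxylate
Product: 4 dimethyl 3,4-dimethoxyfuran-2,5-dicarboxylate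
Conditions: MeI, K2CO3, DMF, 50 °C
Reagents that add atoms: iodomethane, CI
Why: Williamson O-methylation of two acidic enolic hydroxyls (vinylogous acids through the esters); C-alkylation is not expected because it would destroy the furan aromaticity.

Step 3
Reactants: 4 dimethyl 3,4-dimethoxyfuran-2,5-dicarboxylate
Product: 5 3,4-dimethoxyfuran-2,5-dicarboxylic acid
Conditions: NaOH, H2O/MeOH, reflux; then aq. HCl, 0 °C
Reagents that add atoms: sodium hydroxide, [Na+].[OH-]
Why: Ordinary saponification of two aryl-type methyl esters; the methyl ethers and the furan ring are inert to aqueous base, and the diacid should precipitate on acidification in the cold.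

Step 4
Reactants: 5 3,4-dimethoxyfuran-2,5-dicarboxylic acid
Product: 6 3,4-dimethoxyfuran
Conditions: Cu powder, quinoline, 190–200 °C, product distilled out under reduced pressure
Reagents that add atoms: none
Why: Copper-mediated protodecarboxylation of furan-2-carboxylic acids, helped by the electron-rich ring, which protonates easily at the ipso carbon; continuous distillation takes the sensitive furan out of the hot basic medium as it forms.

Step 5
Reactants: 7 methyl propiolate
Product: 8 methyl 3-bromopropiolate
Conditions: NBS, AgNO3 (10 mol%), acetone, rt
Reagents that add atoms: N-bromosuccinimide, O=C1CCC(=O)N1Br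
Why: Silver-catalysed electrophilic bromination of a terminal alkyne through the silver acetylide; 8 is a lachrymator and is taken on directly after filtration and concentration.

Step 6
Reactants: 6 3,4-dimethoxyfuran; 8 methyl 3-bromopropiolate
Product: 10 methyl 2-bromo-3-hydroxy-4,5-dimethoxybenzoate, via oxanorbornadiene 9 (not isolated)
Conditions: PhMe, 80 °C, dark; then CF3CO2H (0.2 equiv), 0 °C → rt
Reagents that add atoms: none
Why: The electron-rich diene 6 and the electron-poor alkyne 8 should combine in a concerted, suprafacial Diels–Alder cycloaddition of normal electron demand that forms C4a–C5 and C8–C8a and closes the six-membered carbocycle as the oxygen-bridged diene 9; the closest known reaction type is the cycloaddition of furans to 3-haloalkynoates followed by acid isomerisation of the 7-oxanorbornadiene to a phenol. Because 6 has a mirror plane through its oxygen only one constitutional adduct is possible, and an alkyne dienophile raises no endo/exo question. The two bridgehead stereocentres of 9 are necessarily cis, arise as a racemate and vanish on aromatisation, so no stereocontrol is needed. Protonation of the bridging oxygen and heterolysis of C5–O give a cyclohexadienyl cation whose charge is shared by C5, by C7 as a methoxy-stabilised oxocarbenium ion and by C8a with help from a bromine lone pair, while the ester sits on the uncharged central carbon C4a. Heterolysis of C8–O would instead place charge on C4a directly beside the ester carbonyl, and this difference is what should direct the opening to C5–O. Loss of the proton from C8, which still bears the hydroxyl, aromatises ring A and leaves the only free phenol on C8, bromine on C8a and the ester carbon as the future C4. The step therefore needs regioselectivity in the bridge opening and chemoselectivity for ionisation over hydrolysis of the enol ethers or displacement of the vinylic bromide; the first is secured by the ester/bromine pattern and the second by a catalytic amount of anhydrous acid in a non-nucleophilic solvent.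

Step 7
Reactants: 10 methyl 2-bromo-3-hydroxy-4,5-dimethoxybenzoate
Product: 11 methyl 3-(benzyloxy)-2-bromo-4,5-dimethoxybenzoate
Conditions: BnBr, K2CO3, DMF, 60 °C
Reagents that add atoms: benzyl bromide, BrCc1ccccc1
Why: Williamson etherification of a phenoxide made more acidic by the ortho bromine; the ester and the aryl bromide do not react with carbonate, and the benzyl group is chosen because it can be removed together with the ring B benzyl at the end.

Step 8
Reactants: 12 3-hydroxy-4,5-dimethoxybenzaldehyde
Product: 13 3-(benzyloxy)-4,5-dimethoxybenzaldehyde
Conditions: BnBr, K2CO3, DMF, rt
Reagents that add atoms: benzyl bromide, BrCc1ccccc1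
Why: Williamson etherification of the only phenol; the aldehyde has no α-hydrogen and is stable to carbonate.

Step 9
Reactants: 13 3-(benzyloxy)-4,5-dimethoxybenzaldehyde
Product: 14 1-[3-(benzyloxy)-4,5-dimethoxyphenyl]ethan-1-ol (racemic)
Conditions: MeMgBr, THF, 0 °C; then sat. aq. NH4Cl
Reagents that add atoms: methylmagnesium bromide, C[Mg]Br
Why: Grignard addition to an aryl aldehyde; the new carbinol centre is formed without control and is erased in step 10, so the racemate is acceptable.

Step 10
Reactants: 14 1-[3-(benzyloxy)-4,5-dimethoxyphenyl]ethan-1-ol (racemic)
Product: 15 1-[3-(benzyloxy)-4,5-dimethoxyphenyl]ethan-1-one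
Conditions: MnO2 (activated, excess), CH2Cl2, rt
Reagents that add atoms: none
Why: Selective oxidation of a benzylic alcohol by activated MnO2; the electron-rich ring and the benzyl ether are not touched under these neutral conditions.

Step 11
Reactants: 15 1-[3-(benzyloxy)-4,5-dimethoxyphenyl]ethan-1-one; 11 methyl 3-(benzyloxy)-2-bromo-4,5-dimethoxybenzoate
Product: 16 1-[3-(benzyloxy)-2-bromo-4,5-dimethoxyphenyl]-3-[3-(benzyloxy)-4,5-dimethoxyphenyl]propane-1,3-dione (mainly as its enol)
Conditions: 15, LiHMDS (2.2 equiv), THF, –78 °C; then 11, –78 °C → rt; then 1 M HCl
Reagents that add atoms: none
Why: Crossed Claisen condensation of a ketone lithium enolate with a non-enolisable ester, driven by deprotonation of the product diketone by the second equivalent of base; the amide base does not attack the bromide, and aryne formation is excluded because neither carbon next to the bromine carries hydrogen.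

Step 12
Reactants: 16 1-[3-(benzyloxy)-2-bromo-4,5-dimethoxyphenyl]-3-[3-(benzyloxy)-4,5-dimethoxyphenyl]propane-1,3-dione
Product: 17 8-(benzyloxy)-2-[3-(benzyloxy)-4,5-dimethoxyphenyl]-6,7-dimethoxy-4H-chromen-4-one
Conditions: CuI (10 mol%), 1,10-phenanthroline (20 mol%), K2CO3, DMF, 110 °C
Reagents that add atoms: none
Why: Intramolecular Ullmann-type O-arylation of the diketone enolate, a known way from 1-(2-bromoaryl)-1,3-diketones to flavones; the enolate oxygen on the ring B side closes ring C at C8a, the ortho carbonyl assists substitution at the bromide, and C-arylation would need a four-membered ring.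

Step 13
Reactants: 17 8-(benzyloxy)-2-[3-(benzyloxy)-4,5-dimethoxyphenyl]-6,7-dimethoxy-4H-chromen-4-one
Product: 18 8-hydroxy-2-(3-hydroxy-4,5-dimethoxyphenyl)-6,7-dimethoxy-4H-chromen-4-one (CNP0264497.0)
Conditions: H2 (1 atm), Pd/C, EtOAc/MeOH, rt
Reagents that add atoms: none
Why: Hydrogenolysis of both benzyl aryl ethers over palladium; the methyl ethers are inert and the vinylogous-ester C2=C3 bond of a flavone should be reduced much more slowly than benzylic C–O bonds are cleaved, provided the reaction is stopped at full conversion.

## Compound list

1 | dimethyl diglycolate (dimethyl 2,2'-oxydiacetate) | COC(=O)COCC(=O)OC | starting material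
2 | dimethyl oxalate | COC(=O)C(=O)OC | starting material
3 | dimethyl 3,4-dihydroxyfuran-2,5-dicarboxylate | COC(=O)c1oc(C(=O)OC)c(O)c1O | intermediate
4 | dimethyl 3,4-dimethoxyfuran-2,5-dicarboxylate | COC(=O)c1oc(C(=O)OC)c(OC)c1OC | intermediate
5 | 3,4-dimethoxyfuran-2,5-dicarboxylic acid | OC(=O)c1oc(C(=O)O)c(OC)c1OC | intermediate
6 | 3,4-dimethoxyfuran | COc1cocc1OC | intermediate
7 | methyl propiolate | C#CC(=O)OC | starting material
8 | methyl 3-bromopropiolate | COC(=O)C#CBr | intermediate
9 | methyl 3-bromo-5,6-dimethoxy-7-oxabicyclo[2.2.1]hepta-2,5-diene-2-carboxylate (racemic, one enantiomer drawn, bridgehead hydrogens cis; not isolated) | COC(=O)C1=C(Br)[C@@H]2O[C@H]1C(OC)=C2OC | intermediate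
10 | methyl 2-bromo-3-hydroxy-4,5-dimethoxybenzoate | COC(=O)c1cc(OC)c(OC)c(O)c1Br | intermediate
11 | methyl 3-(benzyloxy)-2-bromo-4,5-dimethoxybenzoate | COC(=O)c1cc(OC)c(OC)c(OCc2ccccc2)c1Br | intermediate
12 | 3-hydroxy-4,5-dimethoxybenzaldehyde | COc1cc(C=O)cc(O)c1OC | starting material
13 | 3-(benzyloxy)-4,5-dimethoxybenzaldehyde | COc1cc(C=O)cc(OCc2ccccc2)c1OC | intermediate
14 | 1-[3-(benzyloxy)-4,5-dimethoxyphenyl]ethan-1-ol (racemic) | COc1cc(C(C)O)cc(OCc2ccccc2)c1OC | intermediate
15 | 1-[3-(benzyloxy)-4,5-dimethoxyphenyl]ethan-1-one | COc1cc(C(C)=O)cc(OCc2ccccc2)c1OC | intermediate
16 | 1-[3-(benzyloxy)-2-bromo-4,5-dimethoxyphenyl]-3-[3-(benzyloxy)-4,5-dimethoxyphenyl]propane-1,3-dione | COc1cc(C(=O)CC(=O)c2cc(OC)c(OC)c(OCc3ccccc3)c2Br)cc(OCc2ccccc2)c1OC | intermediate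
17 | 8-(benzyloxy)-2-[3-(benzyloxy)-4,5-dimethoxyphenyl]-6,7-dimethoxy-4H-chromen-4-one | COc1cc(-c2cc(=O)c3cc(OC)c(OC)c(OCc4ccccc4)c3o2)cc(OCc2ccccc2)c1OC | intermediate
18 | 8-hydroxy-2-(3-hydroxy-4,5-dimethoxyphenyl)-6,7-dimethoxy-4H-chromen-4-one | COc1cc(-c2cc(=O)c3cc(OC)c(OC)c(O)c3o2)cc(O)c1OC | target

## Step count and risk

Total step count: 13. Longest linear sequence: 9 steps (1, 2, 3, 4, 6, 7, 11, 12, 13). Step 5 and steps 8–10 are side branches.

Step 6 (key step).
- What may go wrong: the cycloaddition may be slow compared with thermal decay of the bromoalkyne. During the acid treatment, the enol ethers of 9 may hydrolyse, bromine may be lost by addition–elimination at the bromoacrylate, or part of the material may open at the other C–O bond.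
- Fallback: the same ring construction, with the halogen introduced after aromatisation. 6 and 7 are heated in PhMe at 100 °C to give racemic methyl 5,6-dimethoxy-7-oxabicyclo[2.2.1]hepta-2,5-diene-2-carboxylate F1, which is not isolated. Catalytic CF3CO2H opens it by the same C5–O ionisation to methyl 3-hydroxy-4,5-dimethoxybenzoate F2. Ortho-selective bromination of this phenol (NBS, catalytic iPr2NH, CH2Cl2, 0 °C) then returns to the route at 10; the only free position ortho to the hydroxyl is the one between OH and the ester.

Step 12.
- What may go wrong: copper may insert slowly into a bromide flanked by two ortho substituents on an electron-rich ring, so that retro-Claisen cleavage of the diketone or protodebromination takes over at 110 °C.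
- Fallback: O1 is placed on C8a before ring C is made, so that the closure becomes a cyclodehydration. From 11, hydroxide substitution assisted by the ortho carboxylate (NaOH, Cu2O cat., H2O/dioxane, 100 °C, ester hydrolysed in the same pot) should give 3-(benzyloxy)-2-hydroxy-4,5-dimethoxybenzoic acid F3. Selective carboxylate methylation (MeI, KHCO3, DMF) gives methyl 3-(benzyloxy)-2-hydroxy-4,5-dimethoxybenzoate F4. Claisen condensation with the enolate of 15 (LiHMDS, 3.5 equiv, THF) gives 1-[3-(benzyloxy)-2-hydroxy-4,5-dimethoxyphenyl]-3-[3-(benzyloxy)-4,5-dimethoxyphenyl]propane-1,3-dione F5. Acid-catalysed cyclodehydration (TsOH cat., PhMe, 80 °C) returns to the route at 17.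

Step 11.
- What may go wrong: acyl transfer to the hindered ortho-bromo ester may be slow, so that self-aldol of 15 and simple proton exchange dominate.
- Fallback: a far more reactive acyl donor under soft enolisation. From 11, saponification (LiOH, THF/H2O) gives 3-(benzyloxy)-2-bromo-4,5-dimethoxybenzoic acid F6. Oxalyl chloride with catalytic DMF gives 3-(benzyloxy)-2-bromo-4,5-dimethoxybenzoyl chloride F7. Direct C-acylation of 15 with it (MgBr2·OEt2, iPr2NEt, CH2Cl2, rt) returns to the route at 16.

Step 13.
- What may go wrong: the C2=C3 bond may be over-reduced to the flavanone, or cleavage of the crowded 8-O-benzyl ether may stall.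
- Fallback: a non-reductive debenzylation directly from 17 with BCl3 and pentamethylbenzene as cation scavenger (CH2Cl2, –78 °C). It leaves the double bond and the methyl ethers (none is peri to the carbonyl) alone and arrives at 18 without any new compound (entry F0).

## Further compounds

F1 | step 6 | methyl 5,6-dimethoxy-7-oxabicyclo[2.2.1]hepta-2,5-diene-2-carboxylate (racemic, one enantiomer drawn) | COC(=O)C1=C[C@@H]2O[C@H]1C(OC)=C2OC
F2 | step 6 | methyl 3-hydroxy-4,5-dimethoxybenzoate | COC(=O)c1cc(O)c(OC)c(OC)c1
F3 | step 12 | 3-(benzyloxy)-2-hydroxy-4,5-dimethoxybenzoic acid | OC(=O)c1cc(OC)c(OC)c(OCc2ccccc2)c1O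
F4 | step 12 | methyl 3-(benzyloxy)-2-hydroxy-4,5-dimethoxybenzoate | COC(=O)c1cc(OC)c(OC)c(OCc2ccccc2)c1O
F5 | step 12 | 1-[3-(benzyloxy)-2-hydroxy-4,5-dimethoxyphenyl]-3-[3-(benzyloxy)-4,5-dimethoxyphenyl]propane-1,3-dione | COc1cc(C(=O)CC(=O)c2cc(OC)c(OC)c(OCc3ccccc3)c2O)cc(OCc2ccccc2)c1OC
F6 | step 11 | 3-(benzyloxy)-2-bromo-4,5-dimethoxybenzoic acid | OC(=O)c1cc(OC)c(OC)c(OCc2ccccc2)c1Br
F7 | step 11 | 3-(benzyloxy)-2-bromo-4,5-dimethoxybenzoyl chloride | O=C(Cl)c1cc(OC)c(OC)c(OCc2ccccc2)c1Br
F0 | step 13 | none | none
A1 | alternative 1 | 3-(benzyloxy)-2-({1-[3-(benzyloxy)-4,5-dimethoxyphenyl]ethenyl}oxy)-4,5-dimethoxybenzoic acid | OC(=O)c1cc(OC)c(OC)c(OCc2ccccc2)c1OC(=C)c1cc(OC)c(OC)c(OCc2ccccc2)c1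
A2 | alternative 1 | 8-(benzyloxy)-2-[3-(benzyloxy)-4,5-dimethoxyphenyl]-6,7-dimethoxy-4H-chromen-4-one | COc1cc(-c2cc(=O)c3cc(OC)c(OC)c(OCc4ccccc4)c3o2)cc(OCc2ccccc2)c1OC
A3 | alternative 2 | {7-(benzyloxy)-2-[3-(benzyloxy)-4,5-dimethoxyphenyl]-5,6-dimethoxy-1-benzofuran-3-yl}oxy(tert-butyl)dimethylsilane | COc1cc(-c2oc3c(OCc4ccccc4)c(OC)c(OC)cc3c2O[Si](C)(C)C(C)(C)C)cc(OCc2ccccc2)c1OC
A4 | alternative 2 | 8-(benzyloxy)-2-[3-(benzyloxy)-4,5-dimethoxyphenyl]-3-chloro-6,7-dimethoxy-4H-chromen-4-one | COc1cc(-c2oc3c(OCc4ccccc4)c(OC)c(OC)cc3c(=O)c2Cl)cc(OCc2ccccc2)c1OC
A5 | alternative 3 | 2-[3-(benzyloxy)-4,5-dimethoxyphenyl]-5-(2,3-dimethoxy-4-oxocyclobut-2-en-1-yl)-4H-pyran-4-one (racemic) | COc1cc(-c2cc(=O)c(C3C(=O)C(OC)=C3OC)co2)cc(OCc2ccccc2)c1OC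
A6 | alternative 3 | 2-[3-(benzyloxy)-4,5-dimethoxyphenyl]-8-hydroxy-6,7-dimethoxy-4H-chromen-4-one | COc1cc(-c2cc(=O)c3cc(OC)c(OC)c(O)c3o2)cc(OCc2ccccc2)c1OC
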